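The data come from a simulation from invented constants; noise was put on by code.

In a closed isothermal flask whose steps are first order, the fractions of the charge at a given time do not depend on the charge. Where the steps are second order, they depend on the product of charge and time, and that product is the invariant.

| setting | east | north-west | flask |
|---|---|---|---|
| substrate | 13 mM | 30 mM | 20 mM |
| remark | run made earlier | run made earlier |  |
| time |  |  | 2.5 h |

| run | time / h | open dimer / % | single ring / % | substrate / % |
|---|---|---|---|---|
| east | 0.0333 | 27.1 | 8.9 | 57.6 |
| east | 0.0833 | 33.3 | 18.9 | 32.2 |
| east | 0.200 | 30.4 | 24.0 | 14.0 |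
| east | 0.500 | 13.0 | 29.9 | 2.8 |
| east | 1.33 | 3.4 | 33.9 | 0 |
| east | 3.00 | 0.7 | 31.7 | 0.6 |
| north-west | 0.0333 | 42.2 | 6.5 | 39.0 |
| north-west | 0.0833 | 40.3 | 10.5 | 18.2 |
| north-west | 0.200 | 27.4 | 13.9 | 4.5 |
| north-west | 0.500 | 14.3 | 17.3 | 0 |
| north-west | 1.33 | 1.0 | 17.0 | 0 |
| north-west | 3.00 | 0 | 19.1 | 0 |

(standard deviation of a reading: 1 percentage point)

- in percentages every species weighs as the substrate in it: one open dimer counts as two

* the moment within 2.5 h at which there is most open dimer
* the amount of open dimer, in percent of the substrate charged, at that time

Either extreme gives the 20 mM flask the peak fraction of open dimer read in the east run, 33.3%. The first-order extreme also keeps the east peak reading's time, 0.0833 h, while the second-order extreme moves it to 0.0541 h.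

The real flask is mixed. Late single ring is lower in the north-west run, 19.1%, than in the east run, 31.7%, so ring closure loses share to a second-order step as the charge rises: a selectivity factor that grows with charge. The peak time of the flask should therefore lie between those two times.

The peak readings also differ, so logarithms give the charge exponent of the peak, the rise in log peak fraction per unit rise in log charge: 0.283, a reading with their scatter. From the east reading, it puts the flask's peak at 37.6%.

The forecast gives 38% (35% to 41%) at 0.065 h (0.045 h to 0.09 h), ending with “Interpolating the observed peaks”.

The flask gives 38.6% at 0.0701 h, a time between the extremes.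

    substrate → single ring (k = 0.0610 /min)
    2 substrate → open dimer (k = 10.0 /M/min)
    substrate + open dimer → open trimer (k = 7.80 /M/min)
    open dimer → ring dimer (k = 0.0400 /min)
    substrate + single ring → side product (k = 2.00 /M/min)

At the flask's best time 13.7% of the charge stands as open trimer, a species absent from the readings. The flask's peak stands 1.00 percentage point above the exponent's reckoning.

For the neighbour with 34 mM, the exponent carried from the north-west reading gives 43.7%. That neighbour's computed peak is 42.7%.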